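**Retrosynthetic overview**
1. Target acid ⇒ trans-fused allylic δ-lactone. C9–H is made last by ring-opening hydrogenolysis of C9–O, and the departing lactone carboxylate becomes the free acid.
2. δ-Lactone ⇒ umbelliferone + spiro vinyl epoxide ester. The key disconnection is the C11–O aryl ether bond (phenoxide opening), followed in the same flask by the acyl C–O bond of the lactone; epoxide ⇒ enone + CH2.
3. δ-Keto ester ⇒ 6-methyl-6-propargylcarvone (alkyne → ester) ⇒ two α′-alkylations of (S)-carvone, which supplies C5 and the carbocycle.
4. Ring order: the cyclohexene (carvone) and the coumarin (umbelliferone) are bought ready-made. The oxirane and then the δ-lactone are built in step 4, and the lactone is opened again in step 5.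

Assumption: the SMILES is read as drawn, which is the (1R,2R,6R) acid; this requires (S)-(+)-carvone.
Locants used below: C5 (CH–isopropenyl), C6, C7 (=CH), C8 (=C–CH3), C9 (CH–CH2OAr), C10 (quaternary), C11 (OCH2). The β face is the face of the C10 methyl and the isopropenyl group; the α face is the face of the propanoate chain.

**Step 1**
Reactants: 1 (S)-(+)-carvone
Product: 3 (5S)-6-methylcarvone (C6 epimer mixture), via lithium dienolate 2 (not isolated)
Conditions: LiN(iPr)2 (1.1 equiv), THF, −78 °C; then MeI (1.3 equiv), −78 to 0 °C
Reagents that add atoms: iodomethane, CI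
Why: Kinetic α′-deprotonation gives the cross-conjugated dienolate and SN2 enolate alkylation puts the methyl group on C10 only; the new centre needs no control because it is planarised again in step 2, and C5 is carried over unchanged from carvone.

**Step 2**
Reactants: 3 (5S)-6-methylcarvone
Product: 5 (5R,6R)-6-methyl-6-propargylcarvone, via tetrasubstituted lithium dienolate 4 (not isolated)
Conditions: LiN(iPr)2 (1.2 equiv), THF, −78 to −10 °C; then propargyl bromide (1.5 equiv), DMPU, −78 °C to rt
Reagents that add atoms: propargyl bromide (3-bromoprop-1-yne), C#CCBr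
Why: This is an enolate alkylation with a reactive propargylic halide in which the C5 isopropenyl group turns pseudoaxial to avoid allylic strain with the C10 methyl group and shields the β face, so the electrophile enters anti to it and sets quaternary C10 (R) with the three-carbon chain trans to isopropenyl; an SN2 electrophile is chosen because acrylates give bicyclo[2.2.2]octanones by double Michael addition with such dienolates.

**Step 3**
Reactants: 5 (5R,6R)-6-methyl-6-propargylcarvone
Product: 6 δ-keto methyl ester (1R,6R)
Conditions: [Rh(cod)Cl]2 (2.5 mol %), P(4-FC6H4)3 (10 mol %), 4-methylpyridine N-oxide (1.5 equiv), MeOH (5 equiv), MeCN, 60 °C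
Reagents that add atoms: methanol, CO; 4-methylpyridine N-oxide, Cc1cc[n+]([O-])cc1
Why: In this rhodium vinylidene-mediated oxygenative addition to a terminal alkyne, alkyne-to-vinylidene isomerisation, oxygen-atom transfer from the N-oxide to the vinylidene carbon and addition of methanol to the metal-bound ketene give the anti-Markovnikov ester CH2CH2CO2Me without touching the enone, the alkenes or the stereocentres.

**Step 4** (key C–O bond formation, one pot)
Reactants: 6 δ-keto methyl ester; 7 umbelliferone
Product: 10 trans-fused aryloxymethyl δ-lactone (4aR,5R,8aR), via spiro vinyl epoxide 8 (not isolated), via tertiary hydroxy ester 9 (not isolated)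
Conditions: trimethylsulfonium iodide (1.3 equiv), KOtBu (1.25 equiv), DMSO–THF, 0 °C to rt; then 7 (1.5 equiv), Cs2CO3 (30 mol %), 85 °C, N2 sweep
Reagents that add atoms: trimethylsulfonium iodide, C[S+](C)C.[I-]
Why: In this Corey–Chaykovsky epoxidation followed by phenoxide SN2 epoxide opening and translactonisation, the unstabilised ylide adds 1,2 to the enone from the α face (axial attack, anti to the axial C10 methyl group) and so places C11 α and oxygen β at C9, the umbelliferone phenoxide then attacks the only unhindered oxirane carbon C11 to form the aryl ether C–O bond with C9 untouched, and the equatorial tertiary alkoxide closes onto the equatorial ester chain to give the trans-fused δ-lactone with loss of methanol.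

**Step 5**
Reactants: 10 trans-fused aryloxymethyl δ-lactone
Product: 11 target acid (1R,2R,6R)
Conditions: Pd(OAc)2 (5 mol %), PBu3 (10 mol %), HCO2H (3 equiv), Et3N (2.5 equiv), 1,4-dioxane, 60 °C; dilute citric acid work-up
Reagents that add atoms: none
Why: Proposed new method: ring-opening decarboxylative transfer hydrogenolysis of a fully substituted allylic δ-lactone, in which zerovalent palladium/PBu3 binds the C7=C8 bond on the α face anti to the C9–O bond and ionises the lactone to a π-allylpalladium species whose tethered carboxylate is exchanged for formate, the σ-allyl form with palladium on the less hindered C7 loses CO2 and passes hydride through a cyclic transition state to the more substituted terminus C9 on the palladium-bearing α face, so that C9–O is replaced by C9–H with inversion (H α, CH2OAr β and equatorial, C9 R), the C7=C8 alkene is restored and the leaving group stays in the molecule as the free acid; the closest known reaction type is the Tsuji-type palladium–formate hydrogenolysis of allylic formates, carbonates and alkenyl oxiranes, which has not been shown for lactones or for a leaving group on a fully substituted ring carbon next to a quaternary centre.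

**Compound list**
1 | (S)-(+)-carvone, (5S)-2-methyl-5-(prop-1-en-2-yl)cyclohex-2-en-1-one | C=C(C)[C@H]1CC=C(C)C(=O)C1 | starting material
2 | lithium cross-conjugated dienolate of 1 | C=C(C)[C@H]1CC=C(C)C([O-])=C1.[Li+] | intermediate
3 | (5S)-2,6-dimethyl-5-(prop-1-en-2-yl)cyclohex-2-en-1-one (6-methylcarvone, C6 epimers, trans major) | C=C(C)[C@H]1CC=C(C)C(=O)C1C | intermediate
4 | lithium tetrasubstituted dienolate of 3 | C=C(C)[C@H]1CC=C(C)C([O-])=C1C.[Li+] | intermediate
5 | (5R,6R)-2,6-dimethyl-5-(prop-1-en-2-yl)-6-(prop-2-yn-1-yl)cyclohex-2-en-1-one | C=C(C)[C@H]1CC=C(C)C(=O)[C@]1(C)CC#C | intermediate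
6 | methyl 3-[(1R,6R)-1,3-dimethyl-2-oxo-6-(prop-1-en-2-yl)cyclohex-3-en-1-yl]propanoate | C=C(C)[C@H]1CC=C(C)C(=O)[C@]1(C)CCC(=O)OC | intermediate
7 | umbelliferone (7-hydroxy-2H-chromen-2-one) | O=c1ccc2ccc(O)cc2o1 | starting material
8 | methyl 3-[(3R,7R,8R)-4,8-dimethyl-7-(prop-1-en-2-yl)-1-oxaspiro[2.5]oct-4-en-8-yl]propanoate (oxirane O β, CH2 α) | C=C(C)[C@H]1CC=C(C)[C@]2(CO2)[C@]1(C)CCC(=O)OC | intermediate
9 | methyl 3-[(1R,2R,6R)-2-hydroxy-1,3-dimethyl-2-{[(2-oxo-2H-chromen-7-yl)oxy]methyl}-6-(prop-1-en-2-yl)cyclohex-3-en-1-yl]propanoate | C=C(C)[C@H]1CC=C(C)[C@](O)(COc2ccc3ccc(=O)oc3c2)[C@]1(C)CCC(=O)OC | intermediate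
10 | (4aR,5R,8aR)-4a,8-dimethyl-8a-{[(2-oxo-2H-chromen-7-yl)oxy]methyl}-5-(prop-1-en-2-yl)-3,4,4a,5,6,8a-hexahydro-2H-chromen-2-one | C=C(C)[C@H]1CC=C(C)[C@@]2(COc3ccc4ccc(=O)oc4c3)OC(=O)CC[C@]12C | intermediate
11 | 3-[(1R,2R,6R)-1,3-dimethyl-2-{[(2-oxo-2H-chromen-7-yl)oxy]methyl}-6-(prop-1-en-2-yl)cyclohex-3-en-1-yl]propanoic acid | C=C(C)[C@H]1CC=C(C)[C@@H](COc2ccc3ccc(=O)oc3c2)[C@]1(C)CCC(=O)O | target

**Total step count:** 5. **Longest linear sequence:** 5 (1 → 11); 7 is bought and enters in step 4.

**Three steps most likely to fail**

**Step 3.** Compound 5 is also a 1,6-enyne (alkyne and isopropenyl group), so the rhodium vinylidene could cycloisomerise before the N-oxide transfers oxygen.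
- The fallback sets out from 3 and comes back at 6, and it replaces the alkyne by an alkene.
- Dienolate 4 is alkylated with allyl bromide, with the same anti selectivity, to the allyl ketone F1.
- Only the monosubstituted alkene is oxidised by an aldehyde-selective nitrite-modified Wacker oxidation (PdCl2(PhCN)2, CuCl2, AgNO2, O2, tBuOH–MeNO2, rt) to the keto aldehyde F2.
- Pinnick oxidation (NaClO2, NaH2PO4, 2-methylbut-2-ene) gives the keto acid F3, and MeI/K2CO3 in DMF gives 6.

**Step 4.** The ketone is flanked by a quaternary carbon and a methyl-bearing alkene carbon, the ylide may also attack the ester, and surplus sulfonium salt O-methylates part of 7.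
- The fallback sets out from 6 and comes back at 10. It separates C–C from C–O bond formation and replaces the sulfur ylide by a lithium carbenoid.
- LiCH2Cl is generated from ICH2Cl and MeLi·LiBr in THF at −78 °C in the presence of 6. It adds to the ketone from the α face, and an acetic acid quench at −78 °C gives the chlorohydrin F4.
- Purified F4 is heated with preformed caesium umbelliferonate (7, Cs2CO3, DMF, 80 °C). It closes to 8, is opened at C11 to 9 and lactonises to 10.

**Step 5 (the new step).** In the rigid trans-fused lactone the C9–O bond is pseudoequatorial, so overlap with the alkene is only partial and ionisation may be slow. Hydride could also go to C7, or the π-allyl species could eliminate to a diene.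
- The fallback uses known chemistry only, sets out from 8 and comes back at 11.
- Step 4 is stopped after its first stage and 8 is isolated by aqueous work-up.
- The strain-driven palladium–formate hydrogenolysis of the alkenyl oxirane (Pd2(dba)3·CHCl3, PBu3, HCO2H, Et3N, dioxane, rt) goes with inversion and delivers hydride to the oxygen-bearing carbon. It gives the homoallylic alcohol F5.
- Mitsunobu etherification with 7 (PPh3, DIAD, toluene, 0 °C to rt) forms the aryl ether C–O bond and gives the target methyl ester F6.
- LiOH in THF–H2O, then acidification to pH 3 (which also recloses any opened coumarin), gives 11.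

**Further compounds**
F1 | step 3 | (5R,6R)-2,6-dimethyl-6-(prop-2-en-1-yl)-5-(prop-1-en-2-yl)cyclohex-2-en-1-one | C=C(C)[C@H]1CC=C(C)C(=O)[C@]1(C)CC=C
F2 | step 3 | 3-[(1R,6R)-1,3-dimethyl-2-oxo-6-(prop-1-en-2-yl)cyclohex-3-en-1-yl]propanal | C=C(C)[C@H]1CC=C(C)C(=O)[C@]1(C)CCC=O
F3 | step 3 | 3-[(1R,6R)-1,3-dimethyl-2-oxo-6-(prop-1-en-2-yl)cyclohex-3-en-1-yl]propanoic acid | C=C(C)[C@H]1CC=C(C)C(=O)[C@]1(C)CCC(=O)O
F4 | step 4 | methyl 3-[(1R,2R,6R)-2-(chloromethyl)-2-hydroxy-1,3-dimethyl-6-(prop-1-en-2-yl)cyclohex-3-en-1-yl]propanoate | C=C(C)[C@H]1CC=C(C)[C@](O)(CCl)[C@]1(C)CCC(=O)OC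
F5 | step 5 | methyl 3-[(1R,2R,6R)-2-(hydroxymethyl)-1,3-dimethyl-6-(prop-1-en-2-yl)cyclohex-3-en-1-yl]propanoate | C=C(C)[C@H]1CC=C(C)[C@@H](CO)[C@]1(C)CCC(=O)OC
F6 | step 5 | methyl 3-[(1R,2R,6R)-1,3-dimethyl-2-{[(2-oxo-2H-chromen-7-yl)oxy]methyl}-6-(prop-1-en-2-yl)cyclohex-3-en-1-yl]propanoate | C=C(C)[C@H]1CC=C(C)[C@@H](COc2ccc3ccc(=O)oc3c2)[C@]1(C)CCC(=O)OC
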